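The target is made from intermediate C, and intermediate C is made from intermediate A, so the question is how much of the charge has passed that stretch when the clock stops.

| setting | Sunday's | Monday's | Wednesday's |
|---|---|---|---|
| substrate | 41 mM | 41 mM | 41 mM |
| reagent | 1.10 equiv | 1.10 equiv | 1.10 equiv |
| temperature | 90 °C | 98 °C | 106 °C |
| time | 4.0 min | 4.0 min | 4.0 min |

    substrate + reagent ⇌ intermediate B (K1 = 560 M⁻¹, k1 = 0.049 M⁻¹ s⁻¹, Ea1 = 85.0 kJ mol⁻¹, ΔH1 = −5.00 kJ mol⁻¹)
    substrate + target → side product (k2 = 0.31 M⁻¹ s⁻¹, Ea2 = 60.0 kJ mol⁻¹)
    intermediate B ⇌ intermediate D (K3 = 43, k3 = 0.068 s⁻¹, Ea3 = 95.0 kJ mol⁻¹, ΔH3 = −54.0 kJ mol⁻¹)
    intermediate A ⇌ intermediate C (K4 = 0.53, k4 = 0.0089 s⁻¹, Ea4 = 98.0 kJ mol⁻¹, ΔH4 = −21.0 kJ mol⁻¹)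
    substrate + reagent → intermediate A (k5 = 3.3 M⁻¹ s⁻¹, Ea5 = 64.0 kJ mol⁻¹)
    intermediate C → target (k6 = 0.0063 s⁻¹, Ea6 = 91.0 kJ mol⁻¹)
    target ⇌ isomer of the product (K7 = 0.17, k7 = 0.0033 s⁻¹, Ea7 = 114 kJ mol⁻¹, ΔH7 = −25.0 kJ mol⁻¹)
    (constants at 90 °C)

* which of these there is most of at the end, counted by the substrate in it, Sunday's (isomer of the product / intermediate C / target / intermediate A)
* which of these there is most of at the end, counted by the substrate in it, Monday's (isomer of the product / intermediate C / target / intermediate A)
* which of these there is most of at the end, counted by the substrate in it, Wednesday's (isomer of the product / intermediate C / target / intermediate A)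
* amount of the one of these that there is most of at the end, in percent of the substrate charged, Sunday's
* amount of the one of these that there is most of at the end, in percent of the substrate charged, Monday's
* amount of the one of these that there is most of at the end, in percent of the substrate charged, Wednesday's

- percent here means substrate units held: one side product counts as two
- the constants hold at 90 °C; other temperatures follow from the activation energies and enthalpies

With reagent at 1.10 equiv, substrate is the limiting reagent. At the start of Sunday's flask substrate goes to intermediate A 67 times as fast as by the forward step alone to intermediate B. The scale of the step to intermediate A, one over its rate constant times the substrate charged, is 7.39 s, shorter than the 112 s that a molecule waits in intermediate A before it moves on. So in this reckoning the charge stands as intermediate A from the start, and the losses to intermediate B and the side product are set aside. Intermediates A and C then form one pool. The end state is plain: the step from C to target has no way back, so the pool ends as target and isomer, with target at 85.5% of the two at Sunday's temperature. How fast it gets there is the real question.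

The first way assumes that A and C are in equilibrium throughout. Intermediate C then holds 34.6% of the pool and leaks to target, which gives a time of 7.64 min. Taken as one exponential decay, that time leaves 59.2% of the pool after Sunday's 4.0 min.

The second way follows one molecule. Intermediate C returns to A at 0.0168 s⁻¹ and goes on to target at 0.0063 s⁻¹, so a molecule needs 3.67 visits to C on average. Each round costs 112 s in A and 43.3 s in C. The product is the drain time, the mean time from intermediate A to target 9.51 min. Taken as one exponential decay in the same way, it leaves 65.7% of the pool in Sunday's flask.

The two ways part, and the first one cheats. It holds C at its equilibrium share from the first moment, but the charge starts in A, and the two times differ by 112 s, one wait in A. The leak to target also runs at 37.5% of the way back. Counted by time spent, molecules sit 72.2% of the round in A, so C has 27.8% of that time, less than the equilibrium share.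

The second way is the one to commit to. The same round, written as one over the A-to-C constant plus one plus one over the equilibrium constant, all over the constant to target, gives 5.34 min at Monday's temperature and 3.09 min at Wednesday's. The pool left is then 47.3% on Monday's and 27.5% on Wednesday's.

Keeping Sunday's share for [intermediate A] and Sunday's end ratio for target against isomer in each flask gives these estimates:

Sunday's flask has intermediate A at 47.4% and target at 29.3%, so A leads.

Monday's flask has intermediate A at 34.1% and target at 45.1%, so target leads.

Wednesday's flask has intermediate A at 19.8% and target at 62.0%, so target leads.

The forecast says intermediate A at 49% for Sunday's, target at 43% for Monday's and target at 62% for Wednesday's, resting on “the slow drain from A through C to the target”, and its Sunday's and Monday's figures differ from those reckoned here.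

The simulation gives intermediate A at 48.6% for Sunday's, target at 42.8% for Monday's and target at 61.9% for Wednesday's.

The run of 4.0 min is shorter than the drain time of 9.51 min in Sunday's flask and longer than the 3.09 min of Wednesday's. Intermediates A and C together stand at 68.8% on Sunday's, 48.5% on Monday's and 27.5% on Wednesday's, against the reckoned 65.7%, 47.3% and 27.5%.

Take Sunday's flask with 0.660 equiv of reagent instead. With less than one equivalent, reagent is the limiting reagent in this flask and the pool starts at that charge. The steps of the drain are first order, so the drain time stays at 9.51 min and intermediate A should stand at 31.3%. The computed flask holds 32.0% of intermediate A, with 28.2% of the substrate left over.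

(The constants used here are those of an exercise; no experiment stands behind them.)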